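The γ-lactone ring (ring oxygen, C6, C7, C11, C12) carries its oxygen on C6 next to the oxygenated C5, the pattern left by anti opening of a cis C5–C6 epoxide. The route therefore rests on disconnecting the lactone O–C6 bond: a (Z)-γ,δ-epoxy enoate, made from (S)-but-3-yn-2-ol, is closed under acid by 5-exo attack of the ester carbonyl oxygen on C6. One operation sets C6 with inversion, frees the C5 hydroxyl and delivers a butenolide whose α-hydroxy ketone and allylic C13 carbon later direct the C4 allylation and the chromium-mediated closure of the ten-membered ring.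

Key step: step 6

Remarks on the chemistry:
- Numbering used throughout: ring carbons C1–C10, with C9 the ketone carbon, C10 the CH(CH3) carbon, C2 the CH(OH) carbon, C4 the C(OH)CH3 carbon, C5 and C8 the isobutyrate-bearing carbons, C6 the lactone O–CH and C7 the ring-fusion CH. C11 is the lactone α-carbon, C12 the lactone carbonyl, C13 the exocyclic methylene; C14 and C15 are the methyls on C10 and C4.
- Assumption: 2,2-dimethoxyacetaldehyde is used as a dried, water-free solution.
- Assumption: the (E)-alkene is drawn for 15–21; any (Z)-isomer should converge at 22.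
- Assumption: (R)-TRIP is expected to give the (2R,3S) adduct in step 9; the antipodal acid would be used if the sense is opposite.

Step 1
Reactants: 1 (S)-but-3-yn-2-ol
Product: 2 (S)-pent-2-yne-1,4-diol
Conditions: n-BuLi (2.1 equiv), THF, −78 °C; (CH2O)n, −78 °C to rt
Reagents that add atoms: formaldehyde (as paraformaldehyde), C=O
Why: Double deprotonation gives the alkoxide–acetylide dianion, whose carbon end adds to formaldehyde (acetylide hydroxymethylation) without touching the carbinol stereocentre.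

Step 2
Reactants: 2 (S)-pent-2-yne-1,4-diol
Product: 3 (S,Z)-pent-2-ene-1,4-diol
Conditions: H2 (1 atm), Pd/CaCO3 poisoned with Pb(OAc)2, quinoline, EtOAc, rt
Reagents that add atoms: none
Why: Lindlar semihydrogenation adds hydrogen syn to the alkyne and should stop at the (Z)-alkene that the later cis-epoxide requires.

Step 3
Reactants: 3 (S,Z)-pent-2-ene-1,4-diol
Product: 4 (S)-1-[(2R,3S)-3-(hydroxymethyl)oxiran-2-yl]ethan-1-ol
Conditions: m-CPBA, CH2Cl2, 0 °C
Reagents that add atoms: m-chloroperoxybenzoic acid, O=C(OO)c1cccc(Cl)c1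
Why: Hydroxyl-directed peracid epoxidation (Henbest type) of a (Z)-allylic alcohol: allylic 1,3-strain holds the C4 hydrogen in the alkene plane and the C4 hydroxyl delivers the peracid to its own face, which should give the threo epoxy alcohol and so sets C5 and the epoxide configuration at C6 from the C4 carbinol.

Step 4
Reactants: 5 methyl 2-[bis(2,2,2-trifluoroethoxy)phosphoryl]acetate
Product: 6 methyl 2-[bis(2,2,2-trifluoroethoxy)phosphoryl]-3-(naphthalen-2-ylmethoxy)propanoate (racemic)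
Conditions: NaH, THF, 0 °C; 2-naphthylmethoxymethyl chloride, 0 °C to rt
Reagents that add atoms: 2-[(chloromethoxy)methyl]naphthalene, ClCOCc1ccc2ccccc2c1
Why: C-Alkylation of the sodium salt of the Still–Gennari phosphonoacetate with the reactive α-chloro ether installs C13 as a naphthylmethyl-protected hydroxymethyl group.

Step 5
Reactants: 4 (S)-1-[(2R,3S)-3-(hydroxymethyl)oxiran-2-yl]ethan-1-ol, 6 methyl 2-[bis(2,2,2-trifluoroethoxy)phosphoryl]-3-(naphthalen-2-ylmethoxy)propanoate
Product: 8 methyl (Z)-3-[(2S,3S)-3-acetyloxiran-2-yl]-2-[(naphthalen-2-ylmethoxy)methyl]prop-2-enoate, via epoxy keto aldehyde 7 (not isolated)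
Conditions: Dess–Martin periodinane, CH2Cl2, 0 °C; filtered solution added to 6, KN(SiMe3)2, 18-crown-6, THF, −78 °C
Reagents that add atoms: none
Why: Dess–Martin oxidation of both alcohols gives the keto aldehyde, and the Still–Gennari modification of the Horner–Wadsworth–Emmons reaction should olefinate only the aldehyde and give the (Z)-enoate in which the ester is cis to the epoxide carbon C6.

Step 6
Reactants: 8 methyl (Z)-3-[(2S,3S)-3-acetyloxiran-2-yl]-2-[(naphthalen-2-ylmethoxy)methyl]prop-2-enoate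
Product: 9 (5R)-5-[(1S)-1-hydroxy-2-oxopropyl]-3-[(naphthalen-2-ylmethoxy)methyl]furan-2(5H)-one
Conditions: camphorsulfonic acid (10 mol%), CH2Cl2, H2O (2 equiv), 0 °C to rt
Reagents that add atoms: water, O
Why: Protonation of the epoxide lets the (Z)-held ester carbonyl oxygen attack C6 from the face opposite the epoxide C6–O bond, giving a 2-methoxyfuranium ion that water converts to the lactone with loss of methanol. The closest known reaction type is the acid-catalysed lactonisation of (Z)-γ,δ-epoxy-α,β-unsaturated esters to γ-(1-hydroxyalkyl)butenolides, an epoxide-opening lactonisation driven by release of oxirane strain. The five-membered lactone ring closes in the 5-exo-tet mode. C6 is set by stereospecific inversion of the (S)-configured epoxide carbon, and C5 keeps the epoxide oxygen with retention, so the threo C5–O/C6–O pattern follows from the cis-epoxide. The step needs attack at C6 and not at C5 (6-endo) and SN2 opening rather than ionisation: C5 is deactivated by the adjacent ketone, the Z-alkene places the carbonyl oxygen within reach of C6 only, the ester on C11 disfavours an allyl cation, and the naphthylmethyl ether is trans to C6 and cannot compete.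

Step 7
Reactants: 9 (5R)-5-[(1S)-1-hydroxy-2-oxopropyl]-3-[(naphthalen-2-ylmethoxy)methyl]furan-2(5H)-one
Product: 10 (5R)-5-[(1S,2S)-1,2-dihydroxy-2-methylpent-4-en-1-yl]-3-[(naphthalen-2-ylmethoxy)methyl]furan-2(5H)-one
Conditions: In powder, allyl bromide, THF/H2O (1:1), rt
Reagents that add atoms: allyl bromide, C=CCBr
Why: Indium-mediated Barbier allylation in aqueous THF is chemoselective for the ketone, and chelation of indium between the C5 hydroxyl and the ketone oxygen (Cram chelate) should direct the allyl group to the face opposite C6, setting C4 with its hydroxyl syn to the C5 oxygen.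

Step 8
Reactants: 10 (5R)-5-[(1S,2S)-1,2-dihydroxy-2-methylpent-4-en-1-yl]-3-[(naphthalen-2-ylmethoxy)methyl]furan-2(5H)-one
Product: 11 (1S,2S)-2-hydroxy-2-methyl-1-[(2R)-4-[(naphthalen-2-ylmethoxy)methyl]-5-oxo-2,5-dihydrofuran-2-yl]pent-4-en-1-yl 2-methylpropanoate
Conditions: i-PrCOCl, pyridine, DMAP (cat.), CH2Cl2, 0 °C
Reagents that add atoms: isobutyryl chloride, CC(C)C(=O)Cl
Why: Acylation with the acid chloride esterifies the secondary C5 hydroxyl selectively over the hindered tertiary C4 hydroxyl.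

Step 9
Reactants: 12 2,2-dimethoxyacetaldehyde
Product: 13 (2R,3S)-1,1-dimethoxy-3-methylpent-4-en-2-ol
Conditions: (Z)-crotylboronic acid pinacol ester, (R)-TRIP phosphoric acid (5 mol%), toluene, −30 °C; aqueous work-up
Reagents that add atoms: (Z)-crotylboronic acid pinacol ester, C/C=C\CB1OC(C)(C)C(C)(C)O1
Why: Chiral phosphoric acid-catalysed crotylboration proceeds through a closed chair transition state, so the (Z)-boronate should give the syn adduct and the catalyst the (2R,3S) enantiomer, which sets the C10 methyl centre and a disposable C9 carbinol centre.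

Step 10
Reactants: 13 (2R,3S)-1,1-dimethoxy-3-methylpent-4-en-2-ol
Product: 14 tert-butyl{[(2R,3S)-1,1-dimethoxy-3-methylpent-4-en-2-yl]oxy}dimethylsilane
Conditions: TBSCl, imidazole, DMF, rt
Reagents that add atoms: tert-butyldimethylsilyl chloride, CC(C)(C)[Si](C)(C)Cl
Why: Standard silylation protects the C9 hydroxyl as a non-chelating silyl ether that later favours Felkin–Anh addition to C8.

Step 11
Reactants: 11 (1S,2S)-2-hydroxy-2-methyl-1-[(2R)-4-[(naphthalen-2-ylmethoxy)methyl]-5-oxo-2,5-dihydrofuran-2-yl]pent-4-en-1-yl 2-methylpropanoate, 14 tert-butyl{[(2R,3S)-1,1-dimethoxy-3-methylpent-4-en-2-yl]oxy}dimethylsilane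
Product: 15 (1S,2S,4E,6S,7R)-7-[(tert-butyldimethylsilyl)oxy]-2-hydroxy-8,8-dimethoxy-2,6-dimethyl-1-[(2R)-4-[(naphthalen-2-ylmethoxy)methyl]-5-oxo-2,5-dihydrofuran-2-yl]oct-4-en-1-yl 2-methylpropanoate
Conditions: second-generation Grubbs catalyst (5 mol%), 14 (3 equiv), CH2Cl2, 40 °C
Reagents that add atoms: none
Why: Olefin cross-metathesis between the unhindered allyl group and the excess vinyl partner should give mainly the (E)-alkene while the trisubstituted, conjugated butenolide alkene stays inert; no acrylate is yet present.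

Step 12
Reactants: 15 the cross-metathesis product
Product: 16 (1S,2S,4E,6S,7R)-7-[(tert-butyldimethylsilyl)oxy]-2-hydroxy-1-[(2R)-4-(hydroxymethyl)-5-oxo-2,5-dihydrofuran-2-yl]-8,8-dimethoxy-2,6-dimethyloct-4-en-1-yl 2-methylpropanoate
Conditions: DDQ, CH2Cl2/pH 7 buffer, 0 °C
Reagents that add atoms: none
Why: Oxidative cleavage of the 2-naphthylmethyl ether by DDQ (as for a p-methoxybenzyl ether) frees the primary allylic alcohol and leaves silyl ether, acetal and esters untouched.

Step 13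
Reactants: 16 the C13 allylic alcohol
Product: 17 (1S,2S,4E,6S,7R)-1-[(2R)-4-(bromomethyl)-5-oxo-2,5-dihydrofuran-2-yl]-7-[(tert-butyldimethylsilyl)oxy]-2-hydroxy-8,8-dimethoxy-2,6-dimethyloct-4-en-1-yl 2-methylpropanoate
Conditions: CBr4, PPh3, CH2Cl2, 0 °C
Reagents that add atoms: carbon tetrabromide, BrC(Br)(Br)Br
Why: Appel bromination converts the primary allylic alcohol into the allylic bromide under neutral conditions that spare the tertiary alcohol.

Step 14
Reactants: 17 the C13 allylic bromide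
Product: 18 (1S,2S,4E,6S,7R)-1-[(2R)-4-(bromomethyl)-5-oxo-2,5-dihydrofuran-2-yl]-7-[(tert-butyldimethylsilyl)oxy]-2-hydroxy-2,6-dimethyl-8-oxooct-4-en-1-yl 2-methylpropanoate
Conditions: LiBF4, MeCN/H2O (50:1), rt
Reagents that add atoms: water, O
Why: Mild Lewis-acid hydrolysis of the dimethyl acetal (LiBF4 in wet acetonitrile) unmasks the C8 aldehyde without cleaving the silyl ether.

Step 15
Reactants: 18 the bromo aldehyde
Product: 19 ten-membered 8-hydroxy α-methylene 6,12-lactone: (E)-C1=C2, C9 OTBS, C5 isobutyrate, C4 tertiary OH (stereocentres as in the SMILES)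
Conditions: CrCl2 (8 equiv), THF, rt, slow addition (final 2 mM)
Reagents that add atoms: none
Why: Intramolecular Nozaki–Hiyama allylation (Barbier reaction mediated by divalent chromium) of the 2-(bromomethyl)enoate type: the allylchromium reagent should add through C7 in a chair transition state on the butenolide face anti to the C5 side chain (C7 trans to C6), its ring-locked geometry giving the anti C7/C8 relationship reinforced by Felkin–Anh control from the C9 silyl ether, while closing the ten-membered ring and creating the α-methylene lactone.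

Step 16
Reactants: 19 the ten-membered 8-hydroxy lactone
Product: 20 5,8-bis(isobutyrate) of 19 (C9 OTBS, C4 OH, (E)-C1=C2)
Conditions: i-PrCOCl, pyridine, DMAP (cat.), CH2Cl2, 0 °C to rt
Reagents that add atoms: isobutyryl chloride, CC(C)C(=O)Cl
Why: Acylation of the secondary C8 hydroxyl, the tertiary C4 hydroxyl being too hindered to react, fixes the alcohol as its isobutyrate and prevents lactone migration.

Step 17
Reactants: 20 the bis(isobutyrate)
Product: 22 oxasilolane bridging C4–O and C2 through SiMe2 (C1 now CH2), via hydrodimethylsilyl ether 21 (not isolated)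
Conditions: (HMe2Si)2NH, neat, 60 °C; then Pt2[(CH2=CHSiMe2)2O]3 (2 mol%), toluene, 60 °C
Reagents that add atoms: 1,1,3,3-tetramethyldisilazane, C[SiH](C)N[SiH](C)C
Why: Tamao–Ito intramolecular hydrosilylation: the silyl hydride tethered to the C4 oxygen should add 5-exo across C1=C2 with silicon on C2, and the two-atom O–Si bridge can only span C4 and C2 on the same face of the ring, which sets C2 syn to the C4 oxygen.

Step 18
Reactants: 22 the oxasilolane
Product: 23 C2 fluorodimethylsilyl compound with free C4 and C9 hydroxyls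
Conditions: HF·pyridine, pyridine, THF, 0 °C to rt
Reagents that add atoms: hydrogen fluoride (as HF·pyridine), F
Why: Fluoride cleaves the silyl ether at C9 and opens the strained Si–O bond of the oxasilolane, leaving the C2–Si bond as a fluorosilane ready for oxidation.

Step 19
Reactants: 23 the fluorosilane diol
Product: 24 C9 ketone bearing the C2 fluorodimethylsilyl group
Conditions: Dess–Martin periodinane, CH2Cl2, rt
Reagents that add atoms: none
Why: Dess–Martin oxidation converts the only secondary alcohol (C9) into the ketone under neutral conditions after the ring alkene has gone, so the C10 and C8 centres are not exposed to base.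

Step 20
Reactants: 24 the keto fluorosilane
Product: 25 target
Conditions: KHF2, m-CPBA, DMF, 0 °C to rt
Reagents that add atoms: m-chloroperoxybenzoic acid, O=C(OO)c1cccc(Cl)c1
Why: Tamao–Fleming oxidation of the fluorosilane with peracid and fluoride replaces silicon by hydroxyl with retention at C2 under non-basic conditions that spare the α-methylene lactone and the α-acyloxy ketone.

Compound list
1 | (S)-but-3-yn-2-ol | C[C@H](O)C#C | starting material
2 | (S)-pent-2-yne-1,4-diol | C[C@H](O)C#CCO | intermediate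
3 | (S,Z)-pent-2-ene-1,4-diol | C[C@H](O)/C=C\CO | intermediate
4 | (S)-1-[(2R,3S)-3-(hydroxymethyl)oxiran-2-yl]ethan-1-ol | C[C@H](O)[C@H]1O[C@H]1CO | intermediate
5 | methyl 2-[bis(2,2,2-trifluoroethoxy)phosphoryl]acetate | COC(=O)CP(=O)(OCC(F)(F)F)OCC(F)(F)F | starting material
6 | methyl 2-[bis(2,2,2-trifluoroethoxy)phosphoryl]-3-(naphthalen-2-ylmethoxy)propanoate (racemic) | COC(=O)C(COCc1ccc2ccccc2c1)P(=O)(OCC(F)(F)F)OCC(F)(F)F | intermediate
7 | (2R,3S)-3-acetyloxirane-2-carbaldehyde | CC(=O)[C@H]1O[C@H]1C=O | intermediate (not isolated)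
8 | methyl (Z)-3-[(2S,3S)-3-acetyloxiran-2-yl]-2-[(naphthalen-2-ylmethoxy)methyl]prop-2-enoate | CC(=O)[C@H]1O[C@H]1/C=C(/COCc2ccc3ccccc3c2)C(=O)OC | intermediate
9 | (5R)-5-[(1S)-1-hydroxy-2-oxopropyl]-3-[(naphthalen-2-ylmethoxy)methyl]furan-2(5H)-one | CC(=O)[C@@H](O)[C@@H]1OC(=O)C(COCc2ccc3ccccc3c2)=C1 | intermediate
10 | (5R)-5-[(1S,2S)-1,2-dihydroxy-2-methylpent-4-en-1-yl]-3-[(naphthalen-2-ylmethoxy)methyl]furan-2(5H)-one | C=CC[C@](C)(O)[C@@H](O)[C@@H]1OC(=O)C(COCc2ccc3ccccc3c2)=C1 | intermediate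
11 | (1S,2S)-2-hydroxy-2-methyl-1-[(2R)-4-[(naphthalen-2-ylmethoxy)methyl]-5-oxo-2,5-dihydrofuran-2-yl]pent-4-en-1-yl 2-methylpropanoate | C=CC[C@](C)(O)[C@@H](OC(=O)C(C)C)[C@@H]1OC(=O)C(COCc2ccc3ccccc3c2)=C1 | intermediate
12 | 2,2-dimethoxyacetaldehyde | COC(OC)C=O | starting material
13 | (2R,3S)-1,1-dimethoxy-3-methylpent-4-en-2-ol | COC(OC)[C@H](O)[C@@H](C)C=C | intermediate
14 | tert-butyl{[(2R,3S)-1,1-dimethoxy-3-methylpent-4-en-2-yl]oxy}dimethylsilane | COC(OC)[C@H](O[Si](C)(C)C(C)(C)C)[C@@H](C)C=C | intermediate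
15 | (1S,2S,4E,6S,7R)-7-[(tert-butyldimethylsilyl)oxy]-2-hydroxy-8,8-dimethoxy-2,6-dimethyl-1-[(2R)-4-[(naphthalen-2-ylmethoxy)methyl]-5-oxo-2,5-dihydrofuran-2-yl]oct-4-en-1-yl 2-methylpropanoate | COC(OC)[C@H](O[Si](C)(C)C(C)(C)C)[C@@H](C)/C=C/C[C@](C)(O)[C@@H](OC(=O)C(C)C)[C@@H]1OC(=O)C(COCc2ccc3ccccc3c2)=C1 | intermediate
16 | (1S,2S,4E,6S,7R)-7-[(tert-butyldimethylsilyl)oxy]-2-hydroxy-1-[(2R)-4-(hydroxymethyl)-5-oxo-2,5-dihydrofuran-2-yl]-8,8-dimethoxy-2,6-dimethyloct-4-en-1-yl 2-methylpropanoate | COC(OC)[C@H](O[Si](C)(C)C(C)(C)C)[C@@H](C)/C=C/C[C@](C)(O)[C@@H](OC(=O)C(C)C)[C@@H]1OC(=O)C(CO)=C1 | intermediate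
17 | (1S,2S,4E,6S,7R)-1-[(2R)-4-(bromomethyl)-5-oxo-2,5-dihydrofuran-2-yl]-7-[(tert-butyldimethylsilyl)oxy]-2-hydroxy-8,8-dimethoxy-2,6-dimethyloct-4-en-1-yl 2-methylpropanoate | COC(OC)[C@H](O[Si](C)(C)C(C)(C)C)[C@@H](C)/C=C/C[C@](C)(O)[C@@H](OC(=O)C(C)C)[C@@H]1OC(=O)C(CBr)=C1 | intermediate
18 | (1S,2S,4E,6S,7R)-1-[(2R)-4-(bromomethyl)-5-oxo-2,5-dihydrofuran-2-yl]-7-[(tert-butyldimethylsilyl)oxy]-2-hydroxy-2,6-dimethyl-8-oxooct-4-en-1-yl 2-methylpropanoate | O=C[C@H](O[Si](C)(C)C(C)(C)C)[C@@H](C)/C=C/C[C@](C)(O)[C@@H](OC(=O)C(C)C)[C@@H]1OC(=O)C(CBr)=C1 | intermediate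
19 | ten-membered α-methylene 6,12-lactone with C8 OH, C9 (R) OTBS, (E)-C1=C2, C4 OH, C5 isobutyrate; C4–C8 and C10 arranged as in 25 | C=C1C(=O)O[C@@H]2[C@@H]1[C@H](O)[C@H](O[Si](C)(C)C(C)(C)C)[C@@H](C)/C=C/C[C@](C)(O)[C@H]2OC(=O)C(C)C | intermediate
20 | 5,8-bis(isobutyrate) of 19 | C=C1C(=O)O[C@@H]2[C@@H]1[C@H](OC(=O)C(C)C)[C@H](O[Si](C)(C)C(C)(C)C)[C@@H](C)/C=C/C[C@](C)(O)[C@H]2OC(=O)C(C)C | intermediate
21 | C4 O-(dimethylsilyl) ether of 20 | C=C1C(=O)O[C@@H]2[C@@H]1[C@H](OC(=O)C(C)C)[C@H](O[Si](C)(C)C(C)(C)C)[C@@H](C)/C=C/C[C@](C)(O[SiH](C)C)[C@H]2OC(=O)C(C)C | intermediate (not isolated)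
22 | 2,2-dimethyl-1,2-oxasilolane spanning C4–O and C2 (C2 S), C9 OTBS, both isobutyrates in place | C=C1C(=O)O[C@@H]2[C@@H]1[C@H](OC(=O)C(C)C)[C@H](O[Si](C)(C)C(C)(C)C)[C@@H](C)C[C@H]3C[C@](C)(O[Si]3(C)C)[C@H]2OC(=O)C(C)C | intermediate
23 | C2 fluorodimethylsilyl compound with free C4 and C9 hydroxyls | C=C1C(=O)O[C@@H]2[C@@H]1[C@H](OC(=O)C(C)C)[C@H](O)[C@@H](C)C[C@H]([Si](C)(C)F)C[C@](C)(O)[C@H]2OC(=O)C(C)C | intermediate
24 | C9 ketone with C2 fluorodimethylsilyl group | C=C1C(=O)O[C@@H]2[C@@H]1[C@H](OC(=O)C(C)C)C(=O)[C@@H](C)C[C@H]([Si](C)(C)F)C[C@](C)(O)[C@H]2OC(=O)C(C)C | intermediate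
25 | target | C=C1C(=O)O[C@@H]2[C@@H]1[C@H](OC(=O)C(C)C)C(=O)[C@@H](C)C[C@H](O)C[C@](C)(O)[C@H]2OC(=O)C(C)C | target

Total step count: 20. Longest linear sequence: 17 steps (steps 1–3, 5–8, 11–20).

Steps most likely to fail

Step 15 (oligomerisation at the dilution needed, migration of the lactone onto the new C8 alkoxide, or loss of facial control in the chair transition state). Fallback: the ring is closed by metathesis and the C7–C8 bond is made intermolecularly before any acrylate exists; it sets out from 11 and 14 and returns at 20. From 14, LiBF4 in wet MeCN should give (2R,3S)-2-[(tert-butyldimethylsilyl)oxy]-3-methylpent-4-enal F1. SmI2 with t-BuOH in THF at −78 °C should couple the ketyl of F1 to C7 of butenolide 11, anti to the C6 substituent, giving the saturated lactone adduct F2 (mixture at C11). i-PrCOCl/pyridine gives the C8 isobutyrate F3. The second-generation Grubbs catalyst should then close the cyclodecene F4. DDQ frees the C13 alcohol F5, and MsCl/Et3N followed by DBU eliminates to the α-methylene lactone 20.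

Step 17 (slow silylation of the hindered tertiary alcohol, alkene migration by platinum hydride, or 6-endo closure). Fallback: intermolecular hydroboration, setting out from 20 and returning at 25. 9-BBN, then NaBO3, should place boron on C2, the alkene carbon remote from the branched C10, giving the C2,C4-diol F6; facial selectivity is the open point here. 2,2-Dimethoxypropane/PPTS gives the acetonide F7, HF·pyridine the C9 alcohol F8, and Dess–Martin oxidation the ketone acetonide F9. Aqueous AcOH removes the acetonide to give 25.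

Step 3 (erosion of facial selectivity because the primary hydroxyl also delivers the peracid). Fallback: reagent-controlled Sharpless epoxidation, setting out from 1 and returning at 4. TBSCl/imidazole gives (S)-tert-butyl(but-3-yn-2-yloxy)dimethylsilane F10. n-BuLi and paraformaldehyde give (S)-4-[(tert-butyldimethylsilyl)oxy]pent-2-yn-1-ol F11. Lindlar hydrogenation gives (S,Z)-4-[(tert-butyldimethylsilyl)oxy]pent-2-en-1-ol F12. Ti(OiPr)4, L-(+)-diethyl tartrate and t-BuOOH should give [(2S,3S)-3-[(1S)-1-[(tert-butyldimethylsilyl)oxy]ethyl]oxiran-2-yl]methanol F13, and n-Bu4NF then gives 4.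

Further compounds
F1 | step 15 | (2R,3S)-2-[(tert-butyldimethylsilyl)oxy]-3-methylpent-4-enal | O=C[C@H](O[Si](C)(C)C(C)(C)C)[C@@H](C)C=C
F2 | step 15 | saturated lactone adduct (C7–C8 bond, C8 OH, C11 bearing CH2O-naphthylmethyl, mixture at C11) | C=CC[C@](C)(O)[C@@H](OC(=O)C(C)C)[C@@H]1OC(=O)C(COCc2ccc3ccccc3c2)[C@H]1[C@H](O)[C@H](O[Si](C)(C)C(C)(C)C)[C@@H](C)C=C
F3 | step 15 | C8 isobutyrate of F2 | C=CC[C@](C)(O)[C@@H](OC(=O)C(C)C)[C@@H]1OC(=O)C(COCc2ccc3ccccc3c2)[C@H]1[C@H](OC(=O)C(C)C)[C@H](O[Si](C)(C)C(C)(C)C)[C@@H](C)C=C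
F4 | step 15 | cyclodecene from ring-closing metathesis of F3 | O=C1O[C@@H]2[C@@H](C1COCc3ccc4ccccc4c3)[C@H](OC(=O)C(C)C)[C@H](O[Si](C)(C)C(C)(C)C)[C@@H](C)/C=C/C[C@](C)(O)[C@H]2OC(=O)C(C)C
F5 | step 15 | C13 alcohol from F4 | O=C1O[C@@H]2[C@@H](C1CO)[C@H](OC(=O)C(C)C)[C@H](O[Si](C)(C)C(C)(C)C)[C@@H](C)/C=C/C[C@](C)(O)[C@H]2OC(=O)C(C)C
F6 | step 17 | C2,C4-diol from hydroboration of 20 | C=C1C(=O)O[C@@H]2[C@@H]1[C@H](OC(=O)C(C)C)[C@H](O[Si](C)(C)C(C)(C)C)[C@@H](C)C[C@H](O)C[C@](C)(O)[C@H]2OC(=O)C(C)C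
F7 | step 17 | C2,C4-acetonide of F6 | C=C1C(=O)O[C@@H]2[C@@H]1[C@H](OC(=O)C(C)C)[C@H](O[Si](C)(C)C(C)(C)C)[C@@H](C)C[C@H]3C[C@](C)(OC(C)(C)O3)[C@H]2OC(=O)C(C)C
F8 | step 17 | C9 alcohol acetonide | C=C1C(=O)O[C@@H]2[C@@H]1[C@H](OC(=O)C(C)C)[C@H](O)[C@@H](C)C[C@H]3C[C@](C)(OC(C)(C)O3)[C@H]2OC(=O)C(C)C
F9 | step 17 | C9 ketone acetonide | C=C1C(=O)O[C@@H]2[C@@H]1[C@H](OC(=O)C(C)C)C(=O)[C@@H](C)C[C@H]3C[C@](C)(OC(C)(C)O3)[C@H]2OC(=O)C(C)C
F10 | step 3 | (S)-tert-butyl(but-3-yn-2-yloxy)dimethylsilane | C[C@H](O[Si](C)(C)C(C)(C)C)C#C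
F11 | step 3 | (S)-4-[(tert-butyldimethylsilyl)oxy]pent-2-yn-1-ol | C[C@H](O[Si](C)(C)C(C)(C)C)C#CCO
F12 | step 3 | (S,Z)-4-[(tert-butyldimethylsilyl)oxy]pent-2-en-1-ol | C[C@H](O[Si](C)(C)C(C)(C)C)/C=C\CO
F13 | step 3 | [(2S,3S)-3-[(1S)-1-[(tert-butyldimethylsilyl)oxy]ethyl]oxiran-2-yl]methanol | C[C@H](O[Si](C)(C)C(C)(C)C)[C@H]1O[C@H]1CO
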